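Bracket [acid] in the flask at 15 h, because the pH follows from it.

| flask | starting material | acid | scavenger | protic impurity | remark | time |
|---|---|---|---|---|---|---|
| teal | 0.020 M | 0.20 mM | 2.2 equiv | 10 mM | run made earlier |  |
| flask | 0.020 M | 0.200 mM | 1.50 equiv | 10.0 mM |  | 15 h |
- teal (time / h: starting material / %, product / %): 0.250: 91.5, 3.1; 0.417: 86.1, 5.7; 0.667: 79.0, 9.4; 1.00: 68.1, 13.0; 2.00: 43.3, 24.5; 3.00: 27.6, 35.1

(each reading ± 0.5 percentage points)
- acid is the free proton; pH is minus the decimal logarithm of its molar concentration
- amounts and yields of weak acid count idle adduct too
- candidate steps: starting material + weak acid <-> idle adduct; starting material + protic impurity -> quenched substrate; starting material + acid -> weak acid + acid + product; weak acid <-> conjugate base + acid; weak acid + scavenger -> scavenged by-product; starting material -> weak acid + product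
- what has gone from starting material into another species counts as reacted, even if it can come back
- no earlier run changes the charge of scavenger; that part of a forecast is a guess
* part of the starting material that has reacted at 15 h
* pH of the solution at 15 h

Start with the floor. The candidate steps return the acid or add to it, so [acid] stays at or above its charge, 0.200 mM. For the ceiling, each product frees at most one weak acid, so [acid] stays below 20.2 mM; I cannot narrow that by hand.

Now raise the floor from the teal run. Take product gained per hour per starting material, late over early, so that the clock drops out:

gain = [24.5 % to 35.1 %, over mean starting material] / [3.1 % in 0.250 h, likewise] = 2.31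

Call this the acid gain, the late product rate constant of the teal run over its early one. The ratio equals the growth of [acid] where all product comes by the acid step; the step from starting material to weak acid + product needs no acid, adds the same to top and bottom, and so pulls the ratio under that growth. It is coarse, since that first reading carries 0.5 percentage points. If the flask holds that gain despite less scavenger, which is a guess, then:

[acid] ≥ gain × charge = 0.462 mM

The forecast gave 99.6 % reacted and pH 3.4, an [acid] of about 0.4 mM, and said of its own figure: “The scavenger effect is a guess”. That lies inside the plain bracket, a little under the raised floor.

The flask gives 96.9 % and pH 3.17.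

    starting material + weak acid ⇌ idle adduct, settled at all times (K = 1380 /M)
    starting material + protic impurity → quenched substrate (k = 0.150 /M/min)
    starting material + acid → weak acid + acid + product (k = 8.96 /M/min)
    weak acid ⇌ conjugate base + acid, settled at all times (K = 2.50 × 10⁻⁴ M)
    weak acid + scavenger → scavenged by-product (k = 0.404 /M/min)
    starting material → weak acid + product (k = 3.67 × 10⁻⁴ /min)

At 15.0 h the flask holds acid at 339 % of charge, above the gain. The neighbour read at 4.0 h also clears it, with 323 %. But the flask is not at rest. Scavenger still stands at 61.5 % and keeps taking weak acid. By 150 h it is down to 46.9 %, scavenged by-product has risen from 0.0116 M to 0.0159 M, and product from 72.2 % to 79.6 %. Starting material goes from 3.12 % to 0 %. Acid falls below the gain, back to 100 % of its charge.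

All runs are calculated for substances that don't exist; noise was put on by code.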